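**Plan** (ent-kaurane numbering: ring A = C1–C5 and C10; C6 = CH2OH on C5; lactone = C10–C20–O–C7(=O)–C8–C9; ring C = C8, C9, C11–C14; ring D = C8, C14, C13, C16, C15; C17 = CH2OH on C16)
Cuts: C16–C17 (formaldehyde aldol), C2=C3 (dehydrogenation), C13–C16 (ring D), C8–C14 plus C9–C11 (ring C, Diels–Alder with butadiene), then ring A and the δ-lactone together, then C1–C10.
Enabling feature: the C1 ketone of ring A stands next to the quaternary spiro atom C10 (semipinacol retron). C10 is also 1,3 to C8, the carbon between the C7 lactone and C15 ketone carbonyls, so C8–C9–C10 can be drawn as an acceptor cyclopropane fused to a γ-lactone (C8, C7, O, C20, C10) that carries a 1-silyloxycyclopentyl group (C1–C5) on C10.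
Key event: heterolysis of C8–C10 with a 1,2-shift of C5 from C1 to C10 enlarges the cyclopentane to ring A and the γ-lactone to the δ-lactone in one act and fixes C10. The cyclopropane, the silyl ether and the C1 stereocentre are helpers that vanish in it.
Forward order: cyclopentanone (C1–C6) → C1–C10 bond → diazoacetoacetate tether → ring A + lactone (step 8) → ring C (step 10) → ring D (step 11) → enone → C17.
Stereochemistry: C5 comes from a catalytic asymmetric hydroxymethylation. It is relayed C5 → C1 (addition anti to C6) → cyclopropane face → C10 (invertive shift). C8/C9 come from the Diels–Alder face anti to C5, C13 from the bridge, C16 from exo attack of formaldehyde.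

Key step: step 8

The bipyridine ligand of step 2 is defined as the enantiomer that delivers the S ketol 3.

**Step 1**
Reactants: 1 3-methylcyclopent-2-en-1-one
Product: 2 1-(trimethylsilyloxy)-3,3-dimethylcyclopent-1-ene
Conditions: MeMgBr, CuI (5 mol %), LiCl (10 mol %), TMSCl, THF, −40 °C
Reagents that add atoms: methylmagnesium bromide C[Mg]Br; chlorotrimethylsilane C[Si](C)(C)Cl
Why: Copper-catalysed conjugate addition of the Grignard reagent with in situ silyl trapping should build the gem-dimethyl carbon C4 and lock the enolate on the carbon next to it (future C5); no stereocentre is formed.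

**Step 2**
Reactants: 2 1-(trimethylsilyloxy)-3,3-dimethylcyclopent-1-ene
Product: 3 (S)-2-(hydroxymethyl)-3,3-dimethylcyclopentan-1-one
Conditions: Sc(OTf)3 (10 mol %), C2-symmetric 6,6′-bis(1-hydroxy-2,2-dimethylpropyl)-2,2′-bipyridine (12 mol %, enantiomer chosen for (S)-3), 35% aq HCHO, DME, −20 °C
Reagents that add atoms: formaldehyde C=O
Why: Catalytic asymmetric aqueous Mukaiyama aldol (hydroxymethylation of a silicon enolate): the chiral scandium–bipyridine complex should shield one enol face so that the small electrophile adds next to the quaternary carbon and sets the S centre, the future C5 and the only centre taken from a catalyst.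

**Step 3**
Reactants: 3 (S)-2-(hydroxymethyl)-3,3-dimethylcyclopentan-1-one
Product: 4 (S)-2-[(tert-butyldiphenylsilyloxy)methyl]-3,3-dimethylcyclopentan-1-one
Conditions: TBDPSCl, imidazole, CH2Cl2, 0 °C to rt
Reagents that add atoms: tert-butyl(chloro)diphenylsilane CC(C)(C)[Si](Cl)(c1ccccc1)c1ccccc1
Why: Standard silylation of a primary alcohol under weakly basic conditions should neither dehydrate the ketol nor epimerise C5, and the bulky ether lasts to the final step.

**Step 4**
Reactants: 4 (S)-2-[(tert-butyldiphenylsilyloxy)methyl]-3,3-dimethylcyclopentan-1-one; 5 2-bromoprop-2-en-1-ol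
Product: 7 (1S,2S)-2-[(tert-butyldiphenylsilyloxy)methyl]-1-(3-hydroxyprop-1-en-2-yl)-3,3-dimethylcyclopentan-1-ol, via lithium 2-lithioallyl oxide 6 (not isolated)
Conditions: 5, t-BuLi (3.1 equiv), Et2O, −78 to 0 °C; added to 4·LaCl3·2LiCl, THF, −78 °C; H2O
Reagents that add atoms: none
Why: Halogen–lithium exchange followed by lanthanide-assisted 1,2-addition of the alkenyllithium: the Lewis acid should favour addition over enolisation and β-elimination, and attack anti to the C5 side chain sets the temporary C1 centre (alkenyl trans to CH2OTBDPS).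

**Step 5**
Reactants: 7 the diol of step 4
Product: 9 tertiary trimethylsilyl ether of 7 (free primary allylic alcohol), via bis(trimethylsilyl) ether 8 (not isolated)
Conditions: TMSOTf (2.5 equiv), 2,6-lutidine, CH2Cl2, −78 to 0 °C; then K2CO3 (cat.), MeOH, 0 °C
Reagents that add atoms: trimethylsilyl triflate C[Si](C)(C)OS(=O)(=O)C(F)(F)F
Why: Exhaustive silylation followed by selective methanolysis of the unhindered primary TMS ether should leave the hindered C1–OTMS group, which blocks O–H insertion in step 8 and serves as the electron push of the 1,2-shift.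

**Step 6**
Reactants: 9 tertiary TMS ether; 10 2,2,6-trimethyl-4H-1,3-dioxin-4-one
Product: 11 acetoacetate of 9 (ester on the C20 oxygen)
Conditions: toluene, 110 °C
Reagents that add atoms: none
Why: Thermal retro-hetero-Diels–Alder cleavage of the dioxinone releases acetylketene, which the primary alcohol traps under neutral conditions (acetoacetylation) and so brings in C7, C8, C15 and C16.

**Step 7**
Reactants: 11 acetoacetate of 9
Product: 12 2-diazoacetoacetate of 9
Conditions: 4-acetamidobenzenesulfonyl azide, Et3N, MeCN, 0 °C to rt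
Reagents that add atoms: 4-acetamidobenzenesulfonyl azide CC(=O)Nc1ccc(cc1)S(=O)(=O)N=[N+]=[N-]
Why: Regitz diazo transfer should take place only at the active methylene C8, and the silyl ethers and the alkene are inert to the mild base.

**Step 8**
Reactants: 12 2-diazoacetoacetate of 9
Product: 15 spiro keto δ-lactone (5R,10S; 8-acetyl; C8 labile), via cyclopropane-fused γ-lactone 13 (not isolated), via silyl enol ether 14 (not isolated)
Conditions: Rh2(OAc)4 (1 mol %), CH2Cl2, reflux, slow addition of 12; cool to 0 °C, Sc(OTf)3 (10 mol %), 0 °C to rt; aq citric acid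
Reagents that add atoms: none
Why: Proposed new method: the rhodium carbenoid from 12 should add syn to the 1,1-disubstituted alkene (the known intramolecular cyclopropanation of allyl diazoacetoacetates, closing the three-membered ring and the γ-lactone through a 5-exo tether) from the face anti to C5, in the staggered rotamer that keeps the small silyloxy oxygen inside next to the C20 tether, so that 13 is born with the C1–C5 bond antiperiplanar to C8–C10. Sc(OTf)3 chelated by the C7/C15 dicarbonyl then polarises C8–C10, the only cyclopropane bond whose rupture leaves a tertiary cation, and as it breaks C5 shifts from C1 to C10 under the push of the silyloxy oxygen, so that the cyclopentane becomes the ring A cyclohexanone and the γ-lactone becomes the δ-lactone along the surviving C8–C9 bond (both six-membered rings arise by one-atom enlargement, not by end-to-end closure), the silyl group passing to the enolate (14) and leaving on work-up. The closest known reaction types are the semipinacol ring expansion of 2,3-epoxy alcohols, the vinylogous α-ketol rearrangement of β-(1-hydroxycycloalkyl) enones and the invertive Lewis acid opening of donor–acceptor cyclopropanes at their most substituted carbon, whereas a 1,2-shift onto a breaking cyclopropane bond has not been shown. C10 is set by inversion at the breaking bond and hence by the cyclopropane configuration, C5 migrates with retention, C1 is erased, and C8 stays labile and is erased in step 9. The step needs C5 and not C2 to migrate, which the higher substitution of C5 and the crowding of the alternative rotamer (C5 wedged between C20 and C8) should secure, and it needs activation at the dicarbonyl to outrun ionisation of the C1–O bond, which the two acceptors on the cyclopropane disfavour. Capture of the cation by the acetyl oxygen (Cloke–Wilson dihydrofuran) is reversible under the Lewis acid, whereas the shift ends in a ketone and should drain the mixture.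

**Step 9**
Reactants: 15 spiro keto δ-lactone
Product: 18 spiro 3-acetyl-5,6-dihydropyran-2-one (C8=C9), via C8 phenylselenide 16 (not isolated), via selenoxide 17 (not isolated)
Conditions: PhSeCl, pyridine, CH2Cl2, 0 °C; then 30% H2O2, 0 °C to rt
Reagents that add atoms: none
Why: Selenenylation of the β-keto lactone at its only acidic C–H followed by selenoxide syn elimination can use only the C9 hydrogens, and the simple C1 ketone is not enolised by pyridine.

**Step 10**
Reactants: 18 spiro 3-acetyl-5,6-dihydropyran-2-one; 19 buta-1,3-diene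
Product: 20 Diels–Alder adduct (cis-fused lactone/cyclohexene; 8-acetyl; C12=C13)
Conditions: 19 (excess), ZnCl2, CH2Cl2–Et2O, 0 °C to rt, sealed tube
Reagents that add atoms: none
Why: Lewis acid-promoted Diels–Alder reaction of a doubly activated 2-acyl-2-enoate (close precedent in 2-acyl and 2-carbalkoxy cyclohexenones with a quaternary γ-carbon): suprafacial addition makes C11 and C14 cis and so sets C8 and C9 together, and the diene should approach the lactone face that bears the flat C1 carbonyl, anti to C5 and its CH2OTBDPS and gem-dimethyl groups.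

**Step 11**
Reactants: 20 Diels–Alder adduct
Product: 22 bicyclo[3.2.1]oct-2-en-6-one (C13–C16 bond; C11=C12), via acetyl enol silane 21 (not isolated)
Conditions: LiHMDS (1.05 equiv), TMSCl, THF, −78 °C; solvent switch; Pd(OAc)2 (1.1 equiv), MeCN, rt
Reagents that add atoms: none
Why: Saegusa–Ito-type chemistry of a 2-silyloxy-1,5-diene (palladium-mediated cycloalkenylation): the acetyl CH3 is the less hindered and, through the geminal lactone carbonyl, the more acidic enolisation site; its divalent palladium enolate has no β-hydrogen and should insert 5-exo into C12=C13 on the face of the acetyl group (C13 fixed by the bridge) before β-hydride elimination to C11=C12, and any enol silane formed at C2 only gives the ring A enone, which step 12 returns to 23.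

**Step 12**
Reactants: 22 bicyclo[3.2.1]oct-2-en-6-one
Product: 23 saturated 1,15-diketone
Conditions: H2 (1 atm), Pd/C, EtOAc, rt
Reagents that add atoms: none
Why: Heterogeneous hydrogenation of the only C=C bond creates no stereocentre and leaves ketones, lactone and silyl ether untouched.

**Step 13**
Reactants: 23 saturated 1,15-diketone
Product: 24 ring A enone (C2=C3)
Conditions: IBX, DMSO–PhF, 75 °C
Reagents that add atoms: none
Why: IBX dehydrogenation of a ketone through its enol can desaturate only C2–C3, because C10 is quaternary and a C13=C16 double bond next to the C15 ketone would violate Bredt's rule.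

**Step 14**
Reactants: 24 ring A enone
Product: 26 16-exo-hydroxymethyl ketone (TBDPS ether of the target), via C15 enol silane 25 (not isolated)
Conditions: TMSOTf, Et3N, CH2Cl2, 0 °C; then 37% aq HCHO, Yb(OTf)3 (10 mol %), THF, rt
Reagents that add atoms: formaldehyde C=O
Why: Soft enolisation followed by a lanthanide-catalysed aqueous Mukaiyama aldol: C16 is the only enolisable position left (C4, C8 and C10 are quaternary), and formaldehyde should add to the exo face of the bicyclic enol ether, syn to the C14 bridge, which also gives the more stable epimer.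

**Step 15**
Reactants: 26 16-exo-hydroxymethyl ketone
Product: 27 target CNP0505075.1
Conditions: HF·pyridine, THF, 0 °C to rt
Reagents that add atoms: none
Why: Fluoride-driven silyl ether cleavage under mildly acidic conditions should spare the β-hydroxy ketone (no retro-aldol, no elimination) and the C16 centre.

**Compound list**
1 | 3-methylcyclopent-2-en-1-one | CC1=CC(=O)CC1 | starting material
2 | 1-(trimethylsilyloxy)-3,3-dimethylcyclopent-1-ene | CC1(C)CCC(O[Si](C)(C)C)=C1 | intermediate
3 | (S)-2-(hydroxymethyl)-3,3-dimethylcyclopentan-1-one | CC1(C)CCC(=O)[C@@H]1CO | intermediate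
4 | (S)-2-[(tert-butyldiphenylsilyloxy)methyl]-3,3-dimethylcyclopentan-1-one | CC1(C)CCC(=O)[C@@H]1CO[Si](c1ccccc1)(c1ccccc1)C(C)(C)C | intermediate
5 | 2-bromoprop-2-en-1-ol | OCC(Br)=C | starting material
6 | lithium 2-lithioprop-2-en-1-olate (not isolated) | [Li]OCC([Li])=C | intermediate
7 | (1S,2S)-2-[(TBDPS-oxy)methyl]-1-(3-hydroxyprop-1-en-2-yl)-3,3-dimethylcyclopentan-1-ol; alkenyl trans, OH cis to the CH2OTBDPS group | CC1(C)CC[C@@](O)(C(=C)CO)[C@@H]1CO[Si](c1ccccc1)(c1ccccc1)C(C)(C)C | intermediate
8 | bis(trimethylsilyl) ether of 7 (not isolated) | CC1(C)CC[C@@](O[Si](C)(C)C)(C(=C)CO[Si](C)(C)C)[C@@H]1CO[Si](c1ccccc1)(c1ccccc1)C(C)(C)C | intermediate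
9 | tertiary (C1) trimethylsilyl ether of 7, primary allylic OH free | CC1(C)CC[C@@](O[Si](C)(C)C)(C(=C)CO)[C@@H]1CO[Si](c1ccccc1)(c1ccccc1)C(C)(C)C | intermediate
10 | 2,2,6-trimethyl-4H-1,3-dioxin-4-one | CC1=CC(=O)OC(C)(C)O1 | starting material
11 | 3-oxobutanoate (acetoacetate) of 9 | CC1(C)CC[C@@](O[Si](C)(C)C)(C(=C)COC(=O)CC(C)=O)[C@@H]1CO[Si](c1ccccc1)(c1ccccc1)C(C)(C)C | intermediate
12 | 2-diazo-3-oxobutanoate of 9 | CC1(C)CC[C@@](O[Si](C)(C)C)(C(=C)COC(=O)C(=[N+]=[N-])C(C)=O)[C@@H]1CO[Si](c1ccccc1)(c1ccccc1)C(C)(C)C | intermediate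
13 | 1-acetyl-3-oxabicyclo[3.1.0]hexan-2-one carrying the (1S,2S)-1-TMSO-2-(TBDPSOCH2)-3,3-dimethylcyclopentyl group on C5 of the bicycle (= C10); C8 added to the alkene face anti to C5 (not isolated) | CC1(C)CC[C@@](O[Si](C)(C)C)([C@@]23COC(=O)[C@]2(C(C)=O)C3)[C@@H]1CO[Si](c1ccccc1)(c1ccccc1)C(C)(C)C | intermediate
14 | trimethylsilyl enol ether (C8=C15, geometry open) of 15 (not isolated) | CC1(C)CCC(=O)[C@]2(COC(=O)C(=C(C)O[Si](C)(C)C)C2)[C@@H]1CO[Si](c1ccccc1)(c1ccccc1)C(C)(C)C | intermediate
15 | (5R,10S) ring A cyclohexanone (C1=O, C4 gem-dimethyl, C5 CH2OTBDPS) spiro at C10 to the δ-lactone C10–C20H2–O–C7(=O)–C8H(acetyl)–C9H2; C8 labile | CC1(C)CCC(=O)[C@]2(COC(=O)C(C(C)=O)C2)[C@@H]1CO[Si](c1ccccc1)(c1ccccc1)C(C)(C)C | intermediate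
16 | 8-phenylselanyl derivative of 15 (not isolated) | CC1(C)CCC(=O)[C@]2(COC(=O)C([Se]c3ccccc3)(C(C)=O)C2)[C@@H]1CO[Si](c1ccccc1)(c1ccccc1)C(C)(C)C | intermediate
17 | selenoxide of 16 (not isolated) | CC1(C)CCC(=O)[C@]2(COC(=O)C([Se](=O)c3ccccc3)(C(C)=O)C2)[C@@H]1CO[Si](c1ccccc1)(c1ccccc1)C(C)(C)C | intermediate
18 | (5R,10S) spiro 3-acetyl-5,6-dihydro-2H-pyran-2-one (C8=C9) | CC1(C)CCC(=O)[C@]2(COC(=O)C(C(C)=O)=C2)[C@@H]1CO[Si](c1ccccc1)(c1ccccc1)C(C)(C)C | intermediate
19 | buta-1,3-diene | C=CC=C | starting material
20 | (5R,8S,9S,10S) adduct: cyclohexene ring C (C12=C13) cis-fused to the lactone, acetyl on C8 syn to H9, C11 syn to the C1 carbonyl | CC1(C)CCC(=O)[C@]2(COC(=O)[C@@]3(C(C)=O)CC=CC[C@H]32)[C@@H]1CO[Si](c1ccccc1)(c1ccccc1)C(C)(C)C | intermediate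
21 | trimethylsilyl enol ether (C15=C16H2) of 20 (not isolated) | CC1(C)CCC(=O)[C@]2(COC(=O)[C@@]3(C(=C)O[Si](C)(C)C)CC=CC[C@H]32)[C@@H]1CO[Si](c1ccccc1)(c1ccccc1)C(C)(C)C | intermediate
22 | tetracycle with bicyclo[3.2.1]octenone C/D rings (C15=O, C16H2, C11=C12), all centres as in 27 | CC1(C)CCC(=O)[C@]2(COC(=O)[C@@]34C[C@@H](C=C[C@H]32)CC4=O)[C@@H]1CO[Si](c1ccccc1)(c1ccccc1)C(C)(C)C | intermediate
23 | 11,12-dihydro derivative of 22 (saturated 1,15-diketone) | CC1(C)CCC(=O)[C@]2(COC(=O)[C@@]34C[C@@H](CC[C@H]32)CC4=O)[C@@H]1CO[Si](c1ccccc1)(c1ccccc1)C(C)(C)C | intermediate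
24 | 2,3-didehydro derivative of 23 (ring A enone) | CC1(C)C=CC(=O)[C@]2(COC(=O)[C@@]34C[C@@H](CC[C@H]32)CC4=O)[C@@H]1CO[Si](c1ccccc1)(c1ccccc1)C(C)(C)C | intermediate
25 | C15 trimethylsilyl enol ether (C15=C16) of 24 (not isolated) | CC1(C)C=CC(=O)[C@]2(COC(=O)[C@@]34C[C@@H](CC[C@H]32)C=C4O[Si](C)(C)C)[C@@H]1CO[Si](c1ccccc1)(c1ccccc1)C(C)(C)C | intermediate
26 | 6-O-TBDPS ether of the target (16R, CH2OH exo, syn to C14) | CC1(C)C=CC(=O)[C@]2(COC(=O)[C@@]34C[C@@H](CC[C@H]32)[C@H](CO)C4=O)[C@@H]1CO[Si](c1ccccc1)(c1ccccc1)C(C)(C)C | intermediate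
27 | CNP0505075.1, (5R,8S,9S,10S,13R,16R)-6,17-dihydroxy-1,15-dioxo-6,7-secokaur-2-en-7,20-olide skeleton | CC1(C)C=CC(=O)[C@]2(COC(=O)[C@@]34C[C@@H](CC[C@H]32)[C@H](CO)C4=O)[C@@H]1CO | target

Total step count: 15. Longest linear sequence: 15 steps (from 1; 5, 10 and 19 are bought).

**Steps most likely to fail**

Step 8. What may go wrong:
- the carbenoid adds to the alkene with poor facial selectivity;
- the cyclopropane opens along C8–C9;
- the C1 silyloxy group is lost by ionisation;
- C2 migrates instead of C5.

The fallback uses known chemistry only. It sets out from 7 and returns at 18, and it puts reagent control in place of the substrate control.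
- Sharpless asymmetric epoxidation of the primary allylic alcohol (Ti(OiPr)4, L-(+)-diisopropyl tartrate, t-BuOOH, 4 Å sieves, CH2Cl2, −20 °C) gives the epoxy diol F1. The oxidant attacks the face that is also the less hindered one.
- TBSCl and imidazole give the primary silyl ether F2.
- BF3·OEt2 (CH2Cl2, −78 °C) triggers the classical semipinacol ring expansion of the 2,3-epoxy alcohol, in which C5 shifts anti to the C10–O bond. The product is the β-hydroxy ketone F3, whose free CH2OH is C9 and whose CH2OTBS is C20.
- Dess–Martin oxidation gives the keto aldehyde F4.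
- Aqueous HF in MeCN at 0 °C removes only the TBS group and gives the hydroxy aldehyde F5.
- Heating with 10 in toluene gives the acetoacetate F6, which closes by intramolecular Knoevenagel condensation (piperidinium acetate, rt) to 18.

Step 11. What may go wrong: protonolysis of the palladium enolate, or 6-endo insertion that leads to a bicyclo[2.2.2]octane. The fallback is carbenoid chemistry. It sets out from 20 and returns at 23, and it replaces steps 11 and 12.
- Detrifluoroacetylative diazo transfer (LiHMDS, CF3CO2CH2CF3, THF, −78 °C) gives the trifluoroacetyl diketone F7.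
- MsN3, Et3N and H2O in MeCN then give the diazomethyl ketone F8.
- Rh2(OAc)4 in CH2Cl2 closes the cyclopropyl ketone F9, in which C16 is bonded to both C12 and C13 (tricyclo[3.2.1.0(2,7)]octan-6-one core). This is a classical reaction of cyclohex-3-enyl diazomethyl ketones.
- SmI2 (THF–MeOH, −78 °C) opens the ketyl along C16–C12, the cyclopropane bond that is exocyclic to the cyclopentanone and overlaps best with the carbonyl π system, and gives 23.

Step 4. What may go wrong: enolisation of 4 followed by β-elimination of the silanolate, or no addition because both partners are hindered. The fallback sets out from 4 and returns at 7.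
- The much smaller ethynylmagnesium bromide (LaCl3·2LiCl, THF, 0 °C) adds anti to the side chain and gives the ethynyl carbinol F10.
- Palladium-catalysed Markovnikov methoxycarbonylation of the terminal alkyne (Pd(OAc)2, 2-pyridyldiphenylphosphine, MsOH, CO, MeOH) gives the α-substituted acrylate F11.
- DIBAL-H (CH2Cl2, −78 °C) reduces the ester to the allylic alcohol 7.

**Further compounds**
F1 | step 8 | epoxy diol: 2-(hydroxymethyl)oxiran-2-yl group on C1 of the (1S,2S)-cyclopentanol, epoxide oxygen on the face set by L-(+)-tartrate | CC1(C)CC[C@@](O)([C@]2(CO)CO2)[C@@H]1CO[Si](c1ccccc1)(c1ccccc1)C(C)(C)C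
F2 | step 8 | primary TBS ether of F1 | CC1(C)CC[C@@](O)([C@]2(CO[Si](C)(C)C(C)(C)C)CO2)[C@@H]1CO[Si](c1ccccc1)(c1ccccc1)C(C)(C)C
F3 | step 8 | (5R,10R)-cyclohexanone with CH2OH (C9) and CH2OTBS (C20) on C10 | CC1(C)CCC(=O)[C@](CO)(CO[Si](C)(C)C(C)(C)C)[C@@H]1CO[Si](c1ccccc1)(c1ccccc1)C(C)(C)C
F4 | step 8 | keto aldehyde (C9 = CHO) from F3 | CC1(C)CCC(=O)[C@](C=O)(CO[Si](C)(C)C(C)(C)C)[C@@H]1CO[Si](c1ccccc1)(c1ccccc1)C(C)(C)C
F5 | step 8 | hydroxy keto aldehyde (C20 OH free) | CC1(C)CCC(=O)[C@](C=O)(CO)[C@@H]1CO[Si](c1ccccc1)(c1ccccc1)C(C)(C)C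
F6 | step 8 | C20 acetoacetate of F5 | CC1(C)CCC(=O)[C@](C=O)(COC(=O)CC(C)=O)[C@@H]1CO[Si](c1ccccc1)(c1ccccc1)C(C)(C)C
F7 | step 11 | 16-trifluoroacetyl derivative of 20 | CC1(C)CCC(=O)[C@]2(COC(=O)[C@@]3(C(=O)CC(=O)C(F)(F)F)CC=CC[C@H]32)[C@@H]1CO[Si](c1ccccc1)(c1ccccc1)C(C)(C)C
F8 | step 11 | diazomethyl ketone (C16 = CHN2) from 20 | CC1(C)CCC(=O)[C@]2(COC(=O)[C@@]3(C(=O)C=[N+]=[N-])CC=CC[C@H]32)[C@@H]1CO[Si](c1ccccc1)(c1ccccc1)C(C)(C)C
F9 | step 11 | cyclopropyl ketone, C16 bonded to C12 and C13 on the face of C15 | CC1(C)CCC(=O)[C@]2(COC(=O)[C@@]34C[C@H]5[C@@H](C[C@H]32)[C@H]5C4=O)[C@@H]1CO[Si](c1ccccc1)(c1ccccc1)C(C)(C)C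
F10 | step 4 | (1S,2S)-1-ethynyl-2-[(TBDPS-oxy)methyl]-3,3-dimethylcyclopentan-1-ol | CC1(C)CC[C@@](O)(C#C)[C@@H]1CO[Si](c1ccccc1)(c1ccccc1)C(C)(C)C
F11 | step 4 | methyl 2-[(1S,2S)-1-hydroxy-2-(TBDPS-oxymethyl)-3,3-dimethylcyclopentyl]acrylate | CC1(C)CC[C@@](O)(C(=C)C(=O)OC)[C@@H]1CO[Si](c1ccccc1)(c1ccccc1)C(C)(C)C
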